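The wanted product, the target, did not last in the earlier runs, and I started there.

| setting | dusk | noon | cedar | ash | oak |
|---|---|---|---|---|---|
| starting material | 0.34 M | 0.50 M | 0.50 M | 0.50 M | 0.50 M |
| coupling partner | 0.35 M | 0.70 M | 0.350 M | 0.350 M | 0.350 M |
| protic impurity | 0.10 M | 0.10 M | 0.100 M | 0.200 M | 0.400 M |
| remark | run made earlier | run made earlier |  |  |  |
| time |  |  | 3.0 min | 3.0 min | 3.0 min |

Cedar, ash and oak differ in their charge of protic impurity, from 0.100 M to 0.400 M, and no earlier run varied it.

| run | time / s | target / % |
|---|---|---|
| dusk | 10.0 | 4.6 |
| dusk | 20.0 | 8.5 |
| dusk | 50.0 | 12.7 |
| dusk | 120 | 9.8 |
| noon | 10.0 | 8.6 |
| noon | 20.0 | 13.7 |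
| noon | 50.0 | 14.8 |
| noon | 120 | 9.8 |

(each reading ± 0.5 percentage points)

- amounts and yields of released group count crystals too
- given per volume of solution although it is solid: crystals
- candidate steps: crystals <-> released group; intermediate <-> target + released group; coupling partner + protic impurity -> quenched reagent; intermediate -> side product; starting material + coupling partner <-> intermediate
- "hardly changes" means that all values lie within two and a half points (for a concentration: within two and a half percent of the largest)
- no earlier run changes the charge of protic impurity; that part of a forecast is a guess

The dusk run stood at 12.7% after 50.0 s but had fallen to 9.8% after 120 s. So something was draining the target, and the candidate steps offered a route: target and released group return to the intermediate, which goes on to side product.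

But percentages hid the useful comparison, so I turned them into concentrations. After 50.0 s, the readings put the target of the noon run at 1.71 times that of the dusk run, while its feed, the product of the charges of starting material and coupling partner, was 2.94 times as large. The logarithm of the first ratio over that of the second read 0.499; I called this the feed order, the power of its feed that the target follows. That reading lies near a square root, as expected for a pre-equilibrium: target and released group appear in equal amounts, so the square of the target follows the intermediate.

My own reckoning was a guess: a feed cut 4.00 times, as much as the impurity rises, put oak at 0.501 of the target in cedar.

* amount of target at the end, in percent of the starting material charged for cedar, ash, oak, in this order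
* how the row runs (hardly changes / falls, then rises / falls all the way / rises all the way / rises, then falls)

The forecast gave 6%, 4.7% and 0.7%, so falls all the way, an oak-to-cedar ratio of 0.117, and it said “The quench rate is a guess”.

The flasks gave 5.38%, 4.75% and 3.75%: hardly changes.

    crystals ⇌ released group, rate k1*(cs1 - [released group]) while solid is left; crystals form when [released group] > cs1 (solubility = 0.250 M, k = 0.107 s⁻¹)
    intermediate ⇌ target + released group (K = 0.174 M, k = 0.311 s⁻¹)
    coupling partner + protic impurity → quenched reagent (k = 0.0413 M⁻¹ s⁻¹)
    intermediate → side product (k = 0.124 s⁻¹)
    starting material + coupling partner ⇌ intermediate (K = 13.1 M⁻¹, k = 0.0321 M⁻¹ s⁻¹)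

Two steps acted together in this shallow row, each a part of the reason. Oak ended at 3.75%, but it reached 24.8% without the way back from target and released group to the intermediate, and 20.4% without the path to side product, and either removal turned the shape. After 3.00 min, cedar held 2.27 times the intermediate of oak, and the feed order turned that into 1.51 for the target, where the flasks gave 1.43. Between cedar and ash, it gave 1.15 against 1.13.

The readings are simulated for substances that don't exist; noise was put on by code.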